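**Strategy.** The last ring closed is ring A, the dihydrofuran ring O1–C2–C3–C3a–C7a of the benzofuran that carries the styryl group. It is cut at C2–C3: C2 is bound to O1 and to the electron-rich benzo ring of the central benzofuran, so its C–H bond is a hydridic acceptor for a diaryl carbene placed at C3. The precursor is an open aryl benzyl ether whose ortho carbon bears a diaryl ketone hydrazone. Oxidation to the diazo compound and Rh2(R-PTAD)4-catalysed 1,5-C–H insertion close ring A and set C3 under catalyst control; acid then equilibrates C2 to trans. The two earlier dihydrobenzofurans are made the same way; a bromine at C4 is exchanged for the hydroxystyryl arm at the end.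

Key step: step 10

Remarks on the chemistry:
- Ring B is the dihydrofuran ring of the central benzofuran (its C5 is bonded to C2 of ring A). Ring C is the dihydrofuran ring of the third benzofuran (its C4 is bonded to C3 of ring B).
- Assumption: Rh2(R-PTAD)4 is taken as the catalyst enantiomer that gives the (3R) series in all three insertions; if the sense of induction is the opposite, Rh2(S-PTAD)4 is used in its place.
- Assumption: alkenylboronate 25 is taken as a purchasable building block.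
- Hydrazones are E/Z mixtures; the geometry is lost on oxidation.

**Step 1**
Reactants: 1 1-bromo-3,5-dimethoxybenzene; 2 3,5-dimethoxybenzoyl chloride
Product: 4 (2-bromo-6-hydroxy-4-methoxyphenyl)(3,5-dimethoxyphenyl)methanone, via dimethoxy ketone 3 (not isolated)
Conditions: AlCl3 (2.5 equiv), CH2Cl2, 0 °C to 40 °C
Reagents that add atoms: none
Why: Friedel–Crafts acylation should occur at the carbon of 1 ortho to bromine and para to a methoxy group (the carbon between the two methoxy groups is more hindered), and excess AlCl3 then cleaves only the methoxy group ortho to the new carbonyl through its six-membered aluminium chelate.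

**Step 2**
Reactants: 4 hydroxy ketone
Product: 5 3-bromo-2-[(3,5-dimethoxyphenyl)(hydrazinylidene)methyl]-5-methoxyphenol
Conditions: N2H4·H2O, EtOH, 80 °C
Reagents that add atoms: hydrazine (used as the hydrate), NN
Why: Hydrazone condensation; the phenol–carbonyl hydrogen bond keeps the C=O in the plane of the bromophenol ring and activates it, so hydrazine should reach this di-ortho-substituted ketone before the bulky ether is in place.

**Step 3**
Reactants: 5 hydroxy hydrazone; 6 4-methoxybenzyl chloride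
Product: 7 hydrazone of (2-bromo-4-methoxy-6-[(4-methoxybenzyl)oxy]phenyl)(3,5-dimethoxyphenyl)methanone
Conditions: K2CO3, DMF, 25 °C
Reagents that add atoms: none
Why: Williamson etherification; the phenoxide formed by K2CO3 is far more nucleophilic than the neutral hydrazone NH2, so benzylation should be O-selective.

**Step 4**
Reactants: 7 hydrazone ether
Product: 10 (2R,3R)-4-bromo-3-(3,5-dimethoxyphenyl)-6-methoxy-2-(4-methoxyphenyl)-2,3-dihydro-1-benzofuran, via diazo compound 8 (not isolated), via cis-dihydrobenzofuran 9 (not isolated)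
Conditions: MnO2, CH2Cl2, 0 °C; filter; Rh2(R-PTAD)4 (1 mol%), CH2Cl2, 0 °C to rt; then TFA, 0 °C to rt
Reagents that add atoms: none
Why: Oxidation to the diazo compound, intramolecular 1,5-C–H insertion of the donor/donor rhodium carbene into the O–CH2 group (C3 fixed by the catalyst, C2 first cis) and TFA-mediated reversible C2–O ionisation that inverts only C2 should give the trans-(2R,3R) ring C.

**Step 5**
Reactants: 11 5-bromo-2-hydroxybenzonitrile; 6 4-methoxybenzyl chloride
Product: 12 5-bromo-2-[(4-methoxybenzyl)oxy]benzonitrile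
Conditions: K2CO3, DMF, 60 °C
Reagents that add atoms: none
Why: Williamson etherification of the phenol.

**Step 6**
Reactants: 10 ring C bromide; 12 nitrile
Product: 15 hydrazone of {5-bromo-2-[(4-methoxybenzyl)oxy]phenyl}[(2R,3R)-3-(3,5-dimethoxyphenyl)-6-methoxy-2-(4-methoxyphenyl)-2,3-dihydro-1-benzofuran-4-yl]methanone, via aryllithium 13 (not isolated), via N-H ketimine 14 (not isolated)
Conditions: t-BuLi (2 equiv), THF, −78 °C; 12, −78 to 0 °C; then AcOH, N2H4·H2O, EtOH, 60 °C
Reagents that add atoms: hydrazine (used as the hydrate), NN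
Why: Bromine–lithium exchange followed by addition of the aryllithium to the nitrile gives a ketimine whose acid-catalysed transimination with hydrazine should deliver the hindered hydrazone without a ketone stage; no stereocentre is touched.

**Step 7**
Reactants: 15 hydrazone
Product: 18 (2R,3R)-5-bromo-3-[(2R,3R)-3-(3,5-dimethoxyphenyl)-6-methoxy-2-(4-methoxyphenyl)-2,3-dihydro-1-benzofuran-4-yl]-2-(4-methoxyphenyl)-2,3-dihydro-1-benzofuran, via diazo compound 16 (not isolated), via cis isomer 17 (not isolated)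
Conditions: MnO2, CH2Cl2, 0 °C; filter; Rh2(R-PTAD)4 (1 mol%), CH2Cl2, 0 °C to rt; then TFA, 0 °C
Reagents that add atoms: none
Why: Same sequence as step 4: the carbene at C3 of ring B inserts into the O–CH2 bond of the 4-methoxybenzyl ether (1,5-C–H insertion favoured over attack on the neighbouring arenes) with C3 set by the catalyst, and TFA equilibration makes C2 trans to give the (2R,3R) ring B.

**Step 8**
Reactants: 18 ring B/ring C bromide
Product: 19 {(2R,3R)-3-[(2R,3R)-3-(3,5-dimethoxyphenyl)-6-methoxy-2-(4-methoxyphenyl)-2,3-dihydro-1-benzofuran-4-yl]-2-(4-methoxyphenyl)-2,3-dihydro-1-benzofuran-5-yl}methanol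
Conditions: Bu3SnCH2OH, Pd(PPh3)4 (5 mol%), 1,4-dioxane, 100 °C
Reagents that add atoms: (tributylstannyl)methanol, OC[Sn](CCCC)(CCCC)CCCC
Why: Migita–Kosugi–Stille coupling transfers the hydroxymethyl group from tin to the aryl bromide and should give the benzylic alcohol in one step.

**Step 9**
Reactants: 19 benzylic alcohol; 5 hydroxy hydrazone
Product: 20 hydrazone of (2-bromo-4-methoxy-6-{[ring B/ring C aryl]methoxy}phenyl)(3,5-dimethoxyphenyl)methanone (the aryl is the 5-yl group of 19)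
Conditions: PPh3, DIAD, THF, 0 °C to rt
Reagents that add atoms: none
Why: Mitsunobu etherification; the phenol of 5 is the only acidic pronucleophile and an achiral primary benzylic carbon is substituted, while the weakly nucleophilic hydrazone NH2 should remain a spectator.

**Step 10**
Reactants: 20 hydrazone ether
Product: 23 (2R,3R)-4-bromo-3-(3,5-dimethoxyphenyl)-6-methoxy-2-{(2R,3R)-3-[(2R,3R)-3-(3,5-dimethoxyphenyl)-6-methoxy-2-(4-methoxyphenyl)-2,3-dihydro-1-benzofuran-4-yl]-2-(4-methoxyphenyl)-2,3-dihydro-1-benzofuran-5-yl}-2,3-dihydro-1-benzofuran, via diazo compound 21 (not isolated), via cis isomer 22 (not isolated)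
Conditions: MnO2, CH2Cl2, 0 °C; filter; Rh2(R-PTAD)4 (2 mol%), CH2Cl2, 0 °C to rt; then TFA, 0 °C
Reagents that add atoms: none
Why: MnO2 dehydrogenates hydrazone 20 to diaryldiazomethane 21, from which Rh2(R-PTAD)4 forms a donor/donor rhodium carbene at C3 that inserts into a C–H bond of the O1–CH2 group; the closest known reaction type is the enantioselective intramolecular C–H insertion of diaryl carbenes into benzyl aryl ethers to give 2,3-diaryl-2,3-dihydrobenzofurans. Ring A (O1–C2–C3–C3a–C7a) closes by C2–C3 bond formation in a 1,5-C–H insertion through a three-centre, hydride-transfer-like transition state. C3 is set by the chiral carboxylate pocket of the catalyst, which fixes the face of the carbene that meets the C–H bond, and C2 first arises cis to C3 as a consequence of the concerted insertion. TFA then ionises the C2–O1 bond reversibly to a benzylic cation stabilised by the para oxygen of the ring B benzo ring, and 5-exo-trig reclosure by the phenol gives the more stable 2,3-trans ring, so that only C2 is inverted and the (2R,3R) configuration results. The step needs 1,5-insertion to win over azine formation and other carbene pathways, which the hydridic C2–H bond (alpha to O1 and to an electron-rich aryl), the five-membered geometry and the shielding ortho bromine should secure, and it needs catalyst control over the four existing stereocentres, which is expected because they lie beyond an aromatic ring. Bromine at C4 stands in for the styryl arm, which would otherwise react with the diazo group.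

**Step 11**
Reactants: 23 octamethyl ether bromide
Product: 24 octaphenol bromide (all eight methoxy groups of 23 as hydroxy groups; configuration unchanged)
Conditions: BBr3, CH2Cl2, −78 °C to rt; then H2O
Reagents that add atoms: none
Why: BBr3 cleaves the eight aryl methyl ethers; this is done before the alkene is present so that no acid-induced cyclisation of a stilbene onto the C3 aryl group can occur, and any reversible opening of the benzylic C2–O bonds can only return the trans rings.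

**Step 12**
Reactants: 24 octaphenol bromide; 25 4-[(E)-2-(4,4,5,5-tetramethyl-1,3,2-dioxaborolan-2-yl)ethenyl]phenol
Product: 26 target CNP0184803.1
Conditions: Pd(OAc)2 (5 mol%), SPhos (10 mol%), K2CO3, 1,4-dioxane/H2O (degassed), 60 °C
Reagents that add atoms: none
Why: Suzuki–Miyaura coupling with retention of the E geometry of the alkenylboronate; the electron-rich SPhos ligand should allow oxidative addition at the hindered bromide, and free phenols are tolerated in aqueous carbonate.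

**Compound list**

1 | 1-bromo-3,5-dimethoxybenzene | COc1cc(Br)cc(OC)c1 | starting material
2 | 3,5-dimethoxybenzoyl chloride | COc1cc(cc(OC)c1)C(Cl)=O | starting material
3 | (2-bromo-4,6-dimethoxyphenyl)(3,5-dimethoxyphenyl)methanone | COc1cc(OC)cc(c1)C(=O)c1c(Br)cc(OC)cc1OC | intermediate (not isolated)
4 | (2-bromo-6-hydroxy-4-methoxyphenyl)(3,5-dimethoxyphenyl)methanone | COc1cc(OC)cc(c1)C(=O)c1c(Br)cc(OC)cc1O | intermediate
5 | 3-bromo-2-[(3,5-dimethoxyphenyl)(hydrazinylidene)methyl]-5-methoxyphenol (E/Z mixture) | COc1cc(OC)cc(c1)C(=NN)c1c(Br)cc(OC)cc1O | intermediate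
6 | 4-methoxybenzyl chloride | COc1ccc(CCl)cc1 | starting material
7 | hydrazone of (2-bromo-4-methoxy-6-[(4-methoxybenzyl)oxy]phenyl)(3,5-dimethoxyphenyl)methanone | COc1cc(OC)cc(c1)C(=NN)c1c(Br)cc(OC)cc1OCc1ccc(OC)cc1 | intermediate
8 | 1-bromo-2-[diazo(3,5-dimethoxyphenyl)methyl]-5-methoxy-3-[(4-methoxybenzyl)oxy]benzene | COc1cc(OC)cc(c1)C(=[N+]=[N-])c1c(Br)cc(OC)cc1OCc1ccc(OC)cc1 | intermediate (not isolated)
9 | (2S,3R)-4-bromo-3-(3,5-dimethoxyphenyl)-6-methoxy-2-(4-methoxyphenyl)-2,3-dihydro-1-benzofuran (cis) | Brc1cc(OC)cc2c1[C@@H](c1cc(OC)cc(OC)c1)[C@@H](c1ccc(OC)cc1)O2 | intermediate (not isolated)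
10 | (2R,3R)-4-bromo-3-(3,5-dimethoxyphenyl)-6-methoxy-2-(4-methoxyphenyl)-2,3-dihydro-1-benzofuran (trans) | Brc1cc(OC)cc2c1[C@@H](c1cc(OC)cc(OC)c1)[C@H](c1ccc(OC)cc1)O2 | intermediate
11 | 5-bromo-2-hydroxybenzonitrile | N#Cc1cc(Br)ccc1O | starting material
12 | 5-bromo-2-[(4-methoxybenzyl)oxy]benzonitrile | COc1ccc(COc2ccc(Br)cc2C#N)cc1 | intermediate
13 | [(2R,3R)-3-(3,5-dimethoxyphenyl)-6-methoxy-2-(4-methoxyphenyl)-2,3-dihydro-1-benzofuran-4-yl]lithium | [Li]c1cc(OC)cc2c1[C@@H](c1cc(OC)cc(OC)c1)[C@H](c1ccc(OC)cc1)O2 | intermediate (not isolated)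
14 | {5-bromo-2-[(4-methoxybenzyl)oxy]phenyl}[(2R,3R)-3-(3,5-dimethoxyphenyl)-6-methoxy-2-(4-methoxyphenyl)-2,3-dihydro-1-benzofuran-4-yl]methanimine | COc1ccc(COc2ccc(Br)cc2C(=N)c2cc(OC)cc3c2[C@@H](c2cc(OC)cc(OC)c2)[C@H](c2ccc(OC)cc2)O3)cc1 | intermediate (not isolated)
15 | hydrazone of the ketone corresponding to 14 (C=N–NH2 in place of C=NH) | COc1ccc(COc2ccc(Br)cc2C(=NN)c2cc(OC)cc3c2[C@@H](c2cc(OC)cc(OC)c2)[C@H](c2ccc(OC)cc2)O3)cc1 | intermediate
16 | diazo compound from 15 (C=N2 in place of C=N–NH2) | COc1ccc(COc2ccc(Br)cc2C(=[N+]=[N-])c2cc(OC)cc3c2[C@@H](c2cc(OC)cc(OC)c2)[C@H](c2ccc(OC)cc2)O3)cc1 | intermediate (not isolated)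
17 | (2S,3R)-5-bromo-3-[(2R,3R)-3-(3,5-dimethoxyphenyl)-6-methoxy-2-(4-methoxyphenyl)-2,3-dihydro-1-benzofuran-4-yl]-2-(4-methoxyphenyl)-2,3-dihydro-1-benzofuran (ring B cis) | Brc1ccc2c(c1)[C@@H](c1cc(OC)cc3c1[C@@H](c1cc(OC)cc(OC)c1)[C@H](c1ccc(OC)cc1)O3)[C@@H](c1ccc(OC)cc1)O2 | intermediate (not isolated)
18 | (2R,3R)-5-bromo-3-[(2R,3R)-3-(3,5-dimethoxyphenyl)-6-methoxy-2-(4-methoxyphenyl)-2,3-dihydro-1-benzofuran-4-yl]-2-(4-methoxyphenyl)-2,3-dihydro-1-benzofuran | Brc1ccc2c(c1)[C@@H](c1cc(OC)cc3c1[C@@H](c1cc(OC)cc(OC)c1)[C@H](c1ccc(OC)cc1)O3)[C@H](c1ccc(OC)cc1)O2 | intermediate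
19 | {(2R,3R)-3-[(2R,3R)-3-(3,5-dimethoxyphenyl)-6-methoxy-2-(4-methoxyphenyl)-2,3-dihydro-1-benzofuran-4-yl]-2-(4-methoxyphenyl)-2,3-dihydro-1-benzofuran-5-yl}methanol | OCc1ccc2c(c1)[C@@H](c1cc(OC)cc3c1[C@@H](c1cc(OC)cc(OC)c1)[C@H](c1ccc(OC)cc1)O3)[C@H](c1ccc(OC)cc1)O2 | intermediate
20 | hydrazone of (2-bromo-4-methoxy-6-{[the 5-yl group of 19]methoxy}phenyl)(3,5-dimethoxyphenyl)methanone | COc1cc(OC)cc(c1)C(=NN)c1c(Br)cc(OC)cc1OCc1ccc2c(c1)[C@@H](c1cc(OC)cc3c1[C@@H](c1cc(OC)cc(OC)c1)[C@H](c1ccc(OC)cc1)O3)[C@H](c1ccc(OC)cc1)O2 | intermediate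
21 | diazo compound from 20 (C=N2 in place of C=N–NH2) | COc1cc(OC)cc(c1)C(=[N+]=[N-])c1c(Br)cc(OC)cc1OCc1ccc2c(c1)[C@@H](c1cc(OC)cc3c1[C@@H](c1cc(OC)cc(OC)c1)[C@H](c1ccc(OC)cc1)O3)[C@H](c1ccc(OC)cc1)O2 | intermediate (not isolated)
22 | ring A cis isomer of 23, (2S,3R) in ring A, (2R,3R) in rings B and C | Brc1cc(OC)cc2c1[C@@H](c1cc(OC)cc(OC)c1)[C@@H](c1ccc3c(c1)[C@@H](c1cc(OC)cc4c1[C@@H](c1cc(OC)cc(OC)c1)[C@H](c1ccc(OC)cc1)O4)[C@H](c1ccc(OC)cc1)O3)O2 | intermediate (not isolated)
23 | (2R,3R)-4-bromo-3-(3,5-dimethoxyphenyl)-6-methoxy-2-{(2R,3R)-3-[(2R,3R)-3-(3,5-dimethoxyphenyl)-6-methoxy-2-(4-methoxyphenyl)-2,3-dihydro-1-benzofuran-4-yl]-2-(4-methoxyphenyl)-2,3-dihydro-1-benzofuran-5-yl}-2,3-dihydro-1-benzofuran | Brc1cc(OC)cc2c1[C@@H](c1cc(OC)cc(OC)c1)[C@H](c1ccc3c(c1)[C@@H](c1cc(OC)cc4c1[C@@H](c1cc(OC)cc(OC)c1)[C@H](c1ccc(OC)cc1)O4)[C@H](c1ccc(OC)cc1)O3)O2 | intermediate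
24 | octaphenol corresponding to 23 (all OMe as OH; all six centres R) | Brc1cc(O)cc2c1[C@@H](c1cc(O)cc(O)c1)[C@H](c1ccc3c(c1)[C@@H](c1cc(O)cc4c1[C@@H](c1cc(O)cc(O)c1)[C@H](c1ccc(O)cc1)O4)[C@H](c1ccc(O)cc1)O3)O2 | intermediate
25 | 4-[(E)-2-(4,4,5,5-tetramethyl-1,3,2-dioxaborolan-2-yl)ethenyl]phenol | Oc1ccc(/C=C/B2OC(C)(C)C(C)(C)O2)cc1 | starting material
26 | 5-[(2R,3R)-6-hydroxy-2-{(2R,3R)-3-[(2R,3R)-3-(3,5-dihydroxyphenyl)-6-hydroxy-2-(4-hydroxyphenyl)-2,3-dihydro-1-benzofuran-4-yl]-2-(4-hydroxyphenyl)-2,3-dihydro-1-benzofuran-5-yl}-4-[(E)-2-(4-hydroxyphenyl)ethenyl]-2,3-dihydro-1-benzofuran-3-yl]benzene-1,3-diol | Oc1ccc(/C=C/c2cc(O)cc3c2[C@@H](c2cc(O)cc(O)c2)[C@H](c2ccc4c(c2)[C@@H](c2cc(O)cc5c2[C@@H](c2cc(O)cc(O)c2)[C@H](c2ccc(O)cc2)O5)[C@H](c2ccc(O)cc2)O4)O3)cc1 | target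

**Totals**

Total step count: 12. Longest linear sequence: 11 steps (steps 1–4 and 6–12; step 5 is a one-step branch, and hydrazone 5 re-enters at step 9).

**Steps most likely to fail**

1. Step 10 (key step). The crowded, di-ortho-substituted diaryl carbene may give poor catalyst-controlled facial selectivity or dimerise to the azine, and the benzylic cation opened during acid equilibration may be captured by a neighbouring electron-rich arene instead of the phenol. The fallback sets out from alcohol 19 and ketone 4 and comes back at 23. Alcohol 19 would be converted with tetrahydrothiophene and HBF4·OEt2 into the benzylic tetrahydrothiophenium tetrafluoroborate F1. Ketone 4 would be reduced with NaBH4 to the o-hydroxybenzhydrol F2, and this treated with 4-methylbenzenesulfinic acid to give the sulfone F3. With Cs2CO3 in CH2Cl2, F3 would release the o-quinone methide F4 and F1 the sulfur ylide F5. Conjugate addition and 5-exo-tet displacement of tetrahydrothiophene ([4+1] annulation) would close ring A directly as the 2,3-trans isomers, 23 and its (2S,3S) ring A diastereomer F6, to be separated by chromatography. This trades catalyst control for a separation of diastereomers.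

2. Step 9. Chemoselectivity may be lost if the hydrazone NH2 reacts with the azodicarboxylate or is N-alkylated, and the electron-rich benzylic alcohol may ionise. The fallback sets out from alcohol 19 and comes back at 20. SOCl2 and pyridine in CH2Cl2 at 0 °C would convert 19 into the benzylic chloride F7, which would alkylate the phenoxide of 5 (Cs2CO3, DMF, 0 °C) in a Williamson etherification that needs neither phosphine nor azodicarboxylate.

3. Step 12. Oxidative addition at the hindered aryl bromide of a phenoxide-rich ring may be slow, and base may open the 2-(4-hydroxyphenyl)dihydrobenzofurans through quinone methides. The fallback sets out from 24 and comes back at 26. Peracetylation (Ac2O, pyridine) would give the octaacetate F8. A Heck reaction with 4-ethenylphenyl acetate F9 (Pd(OAc)2, P(o-tol)3, Et3N, DMF, 90 °C) would give the nonaacetate F10 with the E alkene. Ammonia in methanol at 0 °C would then remove the acetates to give 26.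

**Further compounds**

F1 | step 10 | 1-{[the 5-yl group of 19]methyl}tetrahydrothiophenium tetrafluoroborate | F[B-](F)(F)F.C1CC[S+](C1)Cc1ccc2c(c1)[C@@H](c1cc(OC)cc3c1[C@@H](c1cc(OC)cc(OC)c1)[C@H](c1ccc(OC)cc1)O3)[C@H](c1ccc(OC)cc1)O2
F2 | step 10 | 3-bromo-2-[(3,5-dimethoxyphenyl)(hydroxy)methyl]-5-methoxyphenol (racemic) | COc1cc(OC)cc(c1)C(O)c1c(Br)cc(OC)cc1O
F3 | step 10 | 3-bromo-2-[(3,5-dimethoxyphenyl)(4-methylbenzenesulfonyl)methyl]-5-methoxyphenol (racemic) | COc1cc(OC)cc(c1)C(c1c(Br)cc(OC)cc1O)S(=O)(=O)c1ccc(C)cc1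
F4 | step 10 | 5-bromo-6-[(3,5-dimethoxyphenyl)methylidene]-3-methoxycyclohexa-2,4-dien-1-one (o-quinone methide) | COc1cc(OC)cc(c1)C=C1C(Br)=CC(OC)=CC1=O
F5 | step 10 | sulfur ylide from F1 (tetrahydrothiophenium benzylide) | C1CC[S+](C1)[CH-]c1ccc2c(c1)[C@@H](c1cc(OC)cc3c1[C@@H](c1cc(OC)cc(OC)c1)[C@H](c1ccc(OC)cc1)O3)[C@H](c1ccc(OC)cc1)O2
F6 | step 10 | ring A diastereomer of 23, (2S,3S) in ring A, (2R,3R) in rings B and C | Brc1cc(OC)cc2c1[C@H](c1cc(OC)cc(OC)c1)[C@@H](c1ccc3c(c1)[C@@H](c1cc(OC)cc4c1[C@@H](c1cc(OC)cc(OC)c1)[C@H](c1ccc(OC)cc1)O4)[C@H](c1ccc(OC)cc1)O3)O2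
F7 | step 9 | (2R,3R)-5-(chloromethyl)-3-[(2R,3R)-3-(3,5-dimethoxyphenyl)-6-methoxy-2-(4-methoxyphenyl)-2,3-dihydro-1-benzofuran-4-yl]-2-(4-methoxyphenyl)-2,3-dihydro-1-benzofuran | ClCc1ccc2c(c1)[C@@H](c1cc(OC)cc3c1[C@@H](c1cc(OC)cc(OC)c1)[C@H](c1ccc(OC)cc1)O3)[C@H](c1ccc(OC)cc1)O2
F8 | step 12 | octaacetate of 24 | Brc1cc(OC(C)=O)cc2c1[C@@H](c1cc(OC(C)=O)cc(OC(C)=O)c1)[C@H](c1ccc3c(c1)[C@@H](c1cc(OC(C)=O)cc4c1[C@@H](c1cc(OC(C)=O)cc(OC(C)=O)c1)[C@H](c1ccc(OC(C)=O)cc1)O4)[C@H](c1ccc(OC(C)=O)cc1)O3)O2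
F9 | step 12 | 4-ethenylphenyl acetate | CC(=O)Oc1ccc(C=C)cc1
F10 | step 12 | nonaacetate of 26 | CC(=O)Oc1ccc(/C=C/c2cc(OC(C)=O)cc3c2[C@@H](c2cc(OC(C)=O)cc(OC(C)=O)c2)[C@H](c2ccc4c(c2)[C@@H](c2cc(OC(C)=O)cc5c2[C@@H](c2cc(OC(C)=O)cc(OC(C)=O)c2)[C@H](c2ccc(OC(C)=O)cc2)O5)[C@H](c2ccc(OC(C)=O)cc2)O4)O3)cc1
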